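## Analysis of the target

Halimane numbering is used throughout: ring A is C1–C5 and C10, ring B is C5–C10, C17 is the methyl on C8, C20 the methyl on C9, and C11–C16 the side chain with oxygen on C15.

- The target is a Δ1(10)-octalin. C4 carries a methyl group and the carboxylic acid. C8 carries a methyl group. The quaternary C9 carries C20 and a five-carbon arm that ends in an (E)-trisubstituted allylic propanoate.
- It has four stereocentres, 4S, 5S, 8R and 9S. The methyl groups on C4, C8 and C9 lie on one face of the bicycle; H5, the carboxyl group and the C11 arm lie on the other.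
- Two of the centres are quaternary (C4 and C9). C9 stands between C8 and the sp2 carbon C10, and no heteroatom is nearby to help set it.
- The allylic propanoate is lost under basic, nucleophilic or ionising conditions. Acid can move the 1(10) alkene to the tetrasubstituted 5(10) position. The C4 carboxyl is shielded, so its ester is slow to hydrolyse.
- The hard parts are a two-carbon arm on a fully substituted C9 with control against C8, the remote C4/C5 pair, and the exact placement of the ring alkene at C1=C10.
- The route rests on one feature: C9 is β to C1 through C10. A C1 ketone (ring A) conjugated with a C9=C10 alkene (ring B) can take C11 and C12 from allene as a cyclobutane. The same C1 oxygen later allows the C10–C12 bond to be cut and leaves the alkene at C1=C10.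

## Retrosynthetic reasoning

**Ester and acid (30 ⇒ 29 ⇒ 28 ⇒ 27).** The propanoate is put on last, because neither the organometallic coupling nor the liberation of the hindered C4 acid would spare an allylic ester. The acid is freed from its methyl ester by attack at the methyl carbon, not at the shielded carbonyl. C15 is kept as a silyl ether until after the coupling.

**C12–C13 (27 ⇒ 21 + 25).** The side chain is cut between C12 and C13. C11 is neopentyl and cannot be alkylated, whereas C12 is a normal primary position. The cut puts the whole stereodefined alkene into the small alkenyl iodide 25, which is joined to the primary iodide 21 by an sp3–sp2 cross-coupling with retention of geometry.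

**Oxidation level at C12 (21 ⇒ 20 ⇒ 19).** The iodide comes from alcohol 20 and this from diester 19. The forward reduction has to distinguish the CH2CO2Me ester from the ester on the quaternary C4.

**C10–C12 and the C1=C10 alkene (19 ⇒ 18 ⇒ 16 ⇒ 15 ⇒ 14).** Reconnecting C12 to C10 turns the acetic ester arm into a cyclobutanone (18), with a sulfonate on C1. Forward, an alkoxide-triggered Grob fragmentation cuts C10–C12 and forms C1=C10 in the same event, so the alkene position is fixed by the mechanism. A separate dehydration of a C1 alcohol after ring opening was not chosen: its C10–H would be flanked by the two axial methyl groups on C4 and C8, and elimination towards C2 would compete. The cyclobutanone comes from the exocyclic methylene of photoadduct 14, and the C1 leaving group from its ketone.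

**C9–C11 and C10–C12, the key step (14 ⇒ 12 + 13).** Both bonds are made at once by [2+2] photocycloaddition of allene 13 to enone 12. The fully substituted β-carbon C9 would resist thermal conjugate addition; the excited enone reacts as a diradical and is much less sensitive to that crowding. The forward reaction must bond the central allene carbon to C10 and must come from the face of H5.

**C9=C10 (12 ⇒ 10 ⇒ 9).** The enone is opened at its alkene to the 1,7-diketone 10, which closes ring B by aldol condensation. The methyl ketone is unmasked from a vinyl group (9) immediately before, so the epimerisable position C8, α to that ketone, exists for one step only.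

**Ring A: C3–C4 and C5–C10 (9 ⇐ 8 ⇐ 7 ⇐ 6 ⇒ 3 + 5).** Ring A is cut into the (E)-α-methyl enal 3 and the 2-silyloxydiene 5. A concerted cycloaddition transfers the (E)-geometry of 3 into the relative configuration of C4 and C5 (methyl cis to the C6 chain), and a chiral Lewis acid chooses the face. A stepwise conjugate addition onto a preformed ring was not used, because the incoming chain would have to choose between the methyl face and the ester face of C4 with no reliable bias.

**Starting materials (3 ⇒ 2 ⇒ 1; 5 ⇒ 4; 25 ⇒ 23 ⇒ 22).** Enal 3 is (R)-β-citronellene 1 oxidised at its (E)-methyl group. The C3 stereocentre of 1 becomes C8, its vinyl group becomes C9/C20, and its chain supplies C4–C7. Diene 5 comes from ketone 4, and iodide 25 from butynol 22.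

## Alternatives that were turned down

**Alternative 1:** Ring B would be built first by cutting C7–C8 and C9–C10.
- Forward key step: (E)-2-methylbut-2-enal A1 and (E)-1-(tert-butyldimethylsilyloxy)buta-1,3-diene A2 combine under a chiral oxazaborolidinium catalyst to cyclohexene A3. In A3 the quaternary C9 carries a formyl group and its methyl, C8 carries a cis methyl, and C10 a silyloxy group.
- For it: the vicinal C8/C9 pair, quaternary centre included, comes from one catalytic step and two cheap reagents. On this point it is stronger than the chosen route, which needs a chiral-pool C8 and a photochemical step at a crowded alkene.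
- Against it: ring A, with the second quaternary centre C4 and with C5, must still be annulated onto C10 and C5 of A3, with no element that relates C4/C5 to C8/C9. C10 must change from a silyl ether into the sp2 carbon of the C1=C10 alkene. The formyl group supplies only C11.
- Comparison: the chosen route makes C4 and C5 in one cycloaddition of its own and uses the C1 ketone twice, for the photocycloaddition and for placing the alkene. The two methyl groups on C4 and C8 then relate the two halves by steering the allene.

**Alternative 2:** Both rings would come from one acyclic chain by cutting C5–C10 and C8–C9.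
- Forward key step: an endo intramolecular Diels–Alder reaction promoted by Et2AlCl, in which a C5=C6–C7=C8 diene adds to a C9=C10 enone and ring A forms as the tether ring. The product is the cis-fused C1-keto octalin A4 with the complete side chain.
- For it: two rings and four stereocentres (C5, C8, C9, C10) in one step and no late coupling at C12. In convergence and step economy it is stronger than the chosen route.
- Against it: the dienophile is a β,β-disubstituted enone and therefore poor, and its alkene geometry must be pure because it becomes the configuration of C9. The only stereocentre before cyclisation is an acyclic quaternary C4, which must be made enantioselectively and must then control the diene face (methyl against ester) and, through endo/exo selection, C8 and C9. Afterwards C6=C7 must be hydrogenated beside the C13=C14 alkene, and the C1 ketone still has to become the C1=C10 alkene.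
- Comparison: the chosen route is longer but separates these problems. The ring-A centres come from a concerted intermolecular cycloaddition of an (E)-enal, C9 from a face-selective addition to a rigid bicycle, and the alkene from a fragmentation.

**Alternative 3:** Ring A would be closed by cutting C4–C5 in a Claisen sense.
- Forward key step: the silyl ketene acetal (Et3N, Me3SiOTf, heat) of a six-membered α-methoxycarbonyl lactone, whose carbinol carbon C1 bears the ring-B cyclohexenyl group, rearranges. It forms C4–C5, closes ring A and leaves the C1=C10 alkene, giving the geminal acid ester A5.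
- For it: the alkene appears in its final place by the rearrangement itself, C5 is set by chirality transfer from C1, and no photochemistry is needed. On alkene placement it is as strong as the fragmentation of the chosen route.
- Against it: A5 has two carboxyl carbons on C4. One must be taken down to a methyl group at a neopentyl position (reduce, activate, deoxygenate) while the other survives, and which is which decides the configuration of C4. Ring B with C8, the quaternary C9 and the side chain must exist beforehand, so the hardest centre is moved to an earlier stage without a method for it.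
- Comparison: the chosen route brings C4 in with its methyl group already attached and has a defined step for C9.

Key step: step 10

## Remarks on the chemistry

- The sense of induction in step 4 is assigned from the formyl C–H···O binding model of oxazaborolidinium–enal complexes, which calls for the salt derived from (R)-α,α-diphenylprolinol. If a test run showed the opposite sense, the antipodal salt would be used in the same way.
- Commercial (R)-β-citronellene is taken to be of sufficient enantiomeric purity. Material from its minor enantiomer becomes a diastereomer in step 4 and is removed there.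

## Steps

**Step 1**
Reactants: 1 (3R)-3,7-dimethylocta-1,6-diene [(R)-β-citronellene]
Product: 2 (2E,6R)-2,6-dimethylocta-2,7-dien-1-ol
Conditions: SeO2 (0.1 equiv), t-BuOOH, salicylic acid (0.1 equiv), CH2Cl2, rt
Reagents that add atoms: selenium dioxide, O=[Se]=O (oxygen donor, regenerated); tert-butyl hydroperoxide, CC(C)(C)OO (terminal oxygen source)
Why: Catalytic SeO2 allylic oxidation (ene reaction, then [2,3]-sigmatropic shift) attacks the electron-rich trisubstituted alkene at its (E)-methyl group and should give the (E)-allylic alcohol; the monosubstituted vinyl group and the C6 stereocentre are not involved, and any enal formed by further oxidation is the product of step 2.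

**Step 2**
Reactants: 2 (2E,6R)-2,6-dimethylocta-2,7-dien-1-ol
Product: 3 (2E,6R)-2,6-dimethylocta-2,7-dienal
Conditions: MnO2 (activated, excess), CH2Cl2, rt
Reagents that add atoms: none
Why: Activated manganese dioxide oxidises allylic alcohols to enals under neutral conditions without E/Z isomerisation.

**Step 3**
Reactants: 4 but-3-en-2-one
Product: 5 2-[(triisopropylsilyl)oxy]buta-1,3-diene
Conditions: i-Pr3SiOTf, Et3N, Et2O, 0 °C → rt
Reagents that add atoms: triisopropylsilyl trifluoromethanesulfonate, CC(C)[Si](C(C)C)(C(C)C)OS(=O)(=O)C(F)(F)F
Why: Silyl triflate/amine enol silylation of the methyl ketone gives the 2-silyloxydiene, and the bulky silyl group makes it stable enough to isolate and to survive a Lewis acid.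

**Step 4**
Reactants: 3 (2E,6R)-2,6-dimethylocta-2,7-dienal; 5 2-[(triisopropylsilyl)oxy]buta-1,3-diene
Product: 6 (1S,6S)-1-methyl-6-[(3R)-3-methylpent-4-en-1-yl]-4-[(triisopropylsilyl)oxy]cyclohex-3-ene-1-carbaldehyde
Conditions: 5 (3 equiv), (R)-3,3-diphenyl-1-(2-methylphenyl)tetrahydro-1H,3H-pyrrolo[1,2-c][1,3,2]oxazaborole·HNTf2 (20 mol %), CH2Cl2, −78 → −40 °C
Reagents that add atoms: none
Why: Enantioselective Diels–Alder reaction under chiral oxazaborolidinium catalysis, a known reaction class for α-methyl enals and 2-silyloxydienes. The silyloxy group sends the nucleophilic CH2 terminus of 5 to the β-carbon (C5), so the formyl-bearing C4 ends para to C1; the (E)-geometry of 3 is transferred suprafacially and puts the C4 methyl cis to the C5 chain. The catalyst leaves the Cα-Si/Cβ-Re face of the s-trans enal open, so that C4 and C5 should both form with S configuration.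

**Step 5**
Reactants: 6 (1S,6S)-1-methyl-6-[(3R)-3-methylpent-4-en-1-yl]-4-[(triisopropylsilyl)oxy]cyclohex-3-ene-1-carbaldehyde
Product: 7 (1S,2S)-1-methyl-2-[(3R)-3-methylpent-4-en-1-yl]-4-oxocyclohexane-1-carbaldehyde
Conditions: HF (48% aq.), MeCN, 0 °C
Reagents that add atoms: none
Why: Fluoride-assisted protodesilylation of the silyl enol ether frees the C1 ketone; the aldehyde on the quaternary carbon has no α-hydrogen and cannot epimerise, and no intramolecular aldol is possible because it would close a four-membered ring.

**Step 6**
Reactants: 7 (1S,2S)-1-methyl-2-[(3R)-3-methylpent-4-en-1-yl]-4-oxocyclohexane-1-carbaldehyde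
Product: 8 (1S,2S)-1-methyl-2-[(3R)-3-methylpent-4-en-1-yl]-4-oxocyclohexane-1-carboxylic acid
Conditions: NaClO2, NaH2PO4, 2-methyl-2-butene, t-BuOH/H2O, 0 °C → rt
Reagents that add atoms: sodium chlorite, [Na+].[O-]Cl=O
Why: Pinnick oxidation converts the hindered aldehyde into the acid under buffered conditions, and the large excess of 2-methyl-2-butene traps HOCl so that the vinyl group and the ketone α-positions are not chlorinated.

**Step 7**
Reactants: 8 (1S,2S)-1-methyl-2-[(3R)-3-methylpent-4-en-1-yl]-4-oxocyclohexane-1-carboxylic acid
Product: 9 methyl (1S,2S)-1-methyl-2-[(3R)-3-methylpent-4-en-1-yl]-4-oxocyclohexane-1-carboxylate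
Conditions: Me3SiCHN2, MeOH/toluene, 0 °C → rt
Reagents that add atoms: (trimethylsilyl)diazomethane, C[Si](C)(C)C=[N+]=[N-]
Why: O-Methylation of the carboxylic acid by (trimethylsilyl)diazomethane takes place at the carboxylate oxygen and is therefore insensitive to the quaternary α-carbon that would slow a Fischer esterification.

**Step 8**
Reactants: 9 methyl (1S,2S)-1-methyl-2-[(3R)-3-methylpent-4-en-1-yl]-4-oxocyclohexane-1-carboxylate
Product: 10 methyl (1S,2S)-1-methyl-2-[(3R)-3-methyl-4-oxopentyl]-4-oxocyclohexane-1-carboxylate
Conditions: PdCl2 (10 mol %), CuCl (1 equiv), O2 (1 atm), DMF/H2O (7:1), rt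
Reagents that add atoms: water, O
Why: Tsuji–Wacker oxidation (Markovnikov hydroxypalladation by divalent palladium, then β-hydride elimination) turns the terminal vinyl group into the methyl ketone C9/C20; it is placed here so that the stereocentre C8, now α to a ketone, is exposed for only one further step.

**Step 9**
Reactants: 10 methyl (1S,2S)-1-methyl-2-[(3R)-3-methyl-4-oxopentyl]-4-oxocyclohexane-1-carboxylate
Product: 12 methyl (1S,6R,8aS)-1,5,6-trimethyl-4-oxo-1,2,3,4,6,7,8,8a-octahydronaphthalene-1-carboxylate (bicyclic C1-keto C9=C10 enone; 4S,5S,8R in halimane numbering), via ring-B ketol 11 (not isolated)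
Conditions: pyrrolidine (0.5 equiv), AcOH (0.5 equiv), toluene, 25 → 70 °C
Reagents that add atoms: none
Why: Intramolecular aldol condensation of a 1,7-diketone to a 1-acyl-2-methylcyclohexene through the enamine of the ring ketone; only attack of C10 on C9 can end in a conjugated enone, so the other aldol modes revert. The amine condenses faster with the unhindered ring ketone than with the α-branched methyl ketone, which limits enolisation at C8. In addition the 8R epimer, with C17 pseudoaxial and free of A(1,2) strain against C20, is the expected thermodynamic epimer of 12.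

**Step 10**
Reactants: 12 bicyclic C1-keto C9=C10 enone; 13 propa-1,2-diene (allene)
Product: 14 cis-fused methylenecyclobutane photoadduct (4S,5S,8R,9S,10R): the decalin core of 12 with a four-membered ring C9–C11H2–C12(=CH2)–C10 on the face of H5, C1 ketone and C4 methyl ester retained
Conditions: allene (large excess, condensed), hν (medium-pressure Hg lamp, uranium-glass filter, λ > 340 nm), CH2Cl2, −78 °C
Reagents that add atoms: none
Why: Excitation of the enone and intersystem crossing give a triplet that adds to allene stepwise: the β-carbon C9 bonds to a terminal allene carbon (C11), leaving a triplet 1,4-diradical with spin on C10 and on the central allene carbon, and after spin inversion C10 couples with that central carbon (C12). The closest known reaction type is the [2+2] photocycloaddition of allene to cyclic and 1-acylcycloalkene enones, which gives head-to-head methylenecyclobutanes used as masked acetic ester units. One ring is closed, the cyclobutane C9–C11–C12–C10, by collapse of the 1,4-diradical, and the two-atom bridge allows only cis fusion to ring B. C9 is set by the face of the first bond: the C17 methyl on C8 is pseudoaxial to avoid A(1,2) strain with C20 and the axial C4 methyl lies on the same side, so allene approaches from the face of H5, anti to both. C10 is then fixed by the cis ring fusion, because C12 can reach C10 only from the face on which C11 already sits. Two selectivities are needed: head-to-head regiochemistry, which rests on the known preference of allene to place its methylene-bearing carbon next to the enone α-carbon, and cycloaddition in preference to photoenolisation by hydrogen transfer from C20, which is served by the large excess of allene, the low temperature and an aprotic, base-free medium. The full substitution at C9 that would block a thermal conjugate addition is no obstacle to this diradical pathway.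

**Step 11**
Reactants: 14 cis-fused methylenecyclobutane photoadduct
Product: 15 (1S)-C1 alcohol of 14 (1S,4S,5S,8R,9S,10R; hydroxyl cis to C9 and trans to C12)
Conditions: NaBH4, MeOH, 0 °C → rt
Reagents that add atoms: none
Why: Hydride reduction of the ketone; the C1=O bond avoids eclipsing the C9 arm with its C20 methyl, so C9 stands nearly perpendicular to the carbonyl plane and hydride should enter anti to it, from the side of the flat C12. This places the new C–O bond cis to C9 and trans to C12, the relationship needed in step 14; the hindered methyl ester is not reduced by NaBH4.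

**Step 12**
Reactants: 15 (1S)-C1 alcohol of 14
Product: 16 C1 methanesulfonate of 15
Conditions: MsCl, Et3N, CH2Cl2, 0 °C
Reagents that add atoms: methanesulfonyl chloride, CS(=O)(=O)Cl
Why: Mesylation through sulfene works on hindered secondary alcohols; C10 is quaternary and the medium stays basic, so neither elimination nor ionisation of the cyclobutylcarbinyl sulfonate is expected.

**Step 13**
Reactants: 16 C1 methanesulfonate of 15
Product: 18 cyclobutanone mesylate (C12 ketone in place of the exocyclic methylene of 16; 1S,4S,5S,8R,9S,10R), via spiro ozonide 17 (not isolated)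
Conditions: O3, CH2Cl2, −78 °C; then PPh3, −78 °C → rt
Reagents that add atoms: ozone, [O-][O+]=O
Why: Ozonolysis of the only alkene present, the 1,1-disubstituted exocyclic methylene, with reductive work-up gives the cyclobutanone; the conditions are neutral and cold, so the mesylate is not disturbed.

**Step 14**
Reactants: 18 cyclobutanone mesylate
Product: 19 methyl (1S,5S,6R,8aS)-5-(2-methoxy-2-oxoethyl)-1,5,6-trimethyl-1,2,3,5,6,7,8,8a-octahydronaphthalene-1-carboxylate (Δ1(10) diester; 4S,5S,8R,9S)
Conditions: NaOMe, MeOH, 0 °C → rt
Reagents that add atoms: sodium methoxide, [Na+].[O-]C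
Why: Alkoxide-triggered Grob fragmentation of a β-sulfonyloxy ketone: methoxide adds to the strained cyclobutanone, and the hemiketal alkoxide expels the anti-periplanar C1 mesylate with cleavage of C10–C12, giving the methyl ester on C11 and the C1=C10 alkene in one operation. The alkene position is set by the mechanism and the relief of ring strain drives the step; C4, C5, C8 and C9 are not touched.

**Step 15**
Reactants: 19 Δ1(10) diester
Product: 20 methyl (4S,5S,8R,9S)-12-hydroxy-13,14,15,16-tetranorhalim-1(10)-en-4-carboxylate (primary alcohol HOCH2CH2– on C9)
Conditions: LiBH4 (2 equiv), THF, 0 °C → rt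
Reagents that add atoms: none
Why: Chemoselective ester reduction: the CH2CO2Me ester is reached by borohydride, whereas the ester on the quaternary ring carbon C4 is far more shielded and should remain.

**Step 16**
Reactants: 20 primary alcohol
Product: 21 primary iodide (ICH2CH2– on C9; otherwise as 20)
Conditions: I2, PPh3, imidazole, CH2Cl2, 0 °C → rt
Reagents that add atoms: iodine, II
Why: Appel-type iodination of a primary alcohol by SN2 displacement of the oxyphosphonium group at C12; the trisubstituted ring alkene is inert under these buffered conditions.

**Step 17**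
Reactants: 22 but-2-yn-1-ol
Product: 23 tert-butyl(but-2-yn-1-yloxy)dimethylsilane
Conditions: t-BuMe2SiCl, imidazole, CH2Cl2, rt
Reagents that add atoms: tert-butyldimethylsilyl chloride, CC(C)(C)[Si](C)(C)Cl
Why: Standard silylation of a primary alcohol.

**Step 18**
Reactants: 23 tert-butyl(but-2-yn-1-yloxy)dimethylsilane
Product: 25 (E)-tert-butyl[(3-iodobut-2-en-1-yl)oxy]dimethylsilane, via alkenylzirconocene chloride 24 (not isolated)
Conditions: Cp2Zr(H)Cl (2 equiv), THF, 50 °C; then I2, 0 °C
Reagents that add atoms: iodine, II
Why: syn-Hydrozirconation with excess Cp2Zr(H)Cl equilibrates to the isomer with zirconium on the less hindered, methyl-bearing alkyne carbon; iodinolysis with retention should give the (E)-alkenyl iodide in which iodine is trans to the CH2O group.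

**Step 19**
Reactants: 21 primary iodide; 25 (E)-tert-butyl[(3-iodobut-2-en-1-yl)oxy]dimethylsilane
Product: 27 methyl (4S,5S,8R,9S,13E)-15-[(tert-butyldimethylsilyl)oxy]halima-1(10),13-dien-4-carboxylate (carboxyl carbon on C4), via alkylzinc iodide 26 (not isolated)
Conditions: Zn dust (activated), LiCl, THF, 40 °C; then 25, Pd(PPh3)4 (5 mol %), THF, rt → 50 °C
Reagents that add atoms: none
Why: Negishi cross-coupling: zinc inserts into the primary C–I bond in the presence of the ester, and zerovalent palladium couples the alkylzinc iodide with the alkenyl iodide with retention of geometry, forming C12–C13 and the (13E) alkene.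

**Step 20**
Reactants: 27 silyl ether methyl ester
Product: 28 methyl (4S,5S,8R,9S,13E)-15-hydroxyhalima-1(10),13-dien-4-carboxylate
Conditions: Bu4NF, THF, 0 °C → rt
Reagents that add atoms: none
Why: Fluoride cleaves the Si–O bond of the primary allylic silyl ether; ester and alkenes are inert.

**Step 21**
Reactants: 28 hydroxy methyl ester
Product: 29 (4S,5S,8R,9S,13E)-15-hydroxyhalima-1(10),13-dien-4-carboxylic acid
Conditions: NaSEt (6 equiv), DMF, 100 °C; then 0.5 M HCl, 0 °C
Reagents that add atoms: none
Why: Thiolate demethylation by SN2 attack at the ester methyl carbon does not depend on access to the shielded C4 carbonyl, which makes ordinary saponification slow; the alkenes and the allylic alkoxide are unaffected, and the brief cold acidification does not move the 1(10) alkene.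

**Step 22**
Reactants: 29 hydroxy acid
Product: 30 (1S,5S,6R,8aS)-1,5,6-trimethyl-5-[(3E)-3-methyl-5-(propanoyloxy)pent-3-en-1-yl]-1,2,3,5,6,7,8,8a-octahydronaphthalene-1-carboxylic acid (CNP0223570.1)
Conditions: (EtCO)2O, pyridine, 4-(dimethylamino)pyridine (0.1 equiv), CH2Cl2, 0 °C → rt; then aq. NaHCO3/THF, rt; pH 4 buffer
Reagents that add atoms: propanoic anhydride, CCC(=O)OC(=O)CC
Why: Nucleophile-catalysed O-acylation of the primary allylic alcohol; any mixed anhydride formed at the hindered acid is hydrolysed at its unhindered propanoyl carbonyl during the bicarbonate work-up, which returns the free acid and leaves the propanoate ester.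

## Compound list

1 | (3R)-3,7-dimethylocta-1,6-diene [(R)-β-citronellene] | C=C[C@H](C)CCC=C(C)C | starting material
2 | (2E,6R)-2,6-dimethylocta-2,7-dien-1-ol | C=C[C@H](C)CC/C=C(\C)CO | intermediate
3 | (2E,6R)-2,6-dimethylocta-2,7-dienal | C=C[C@H](C)CC/C=C(\C)C=O | intermediate
4 | but-3-en-2-one | CC(=O)C=C | starting material
5 | 2-[(triisopropylsilyl)oxy]buta-1,3-diene | C=CC(=C)O[Si](C(C)C)(C(C)C)C(C)C | intermediate
6 | (1S,6S)-1-methyl-6-[(3R)-3-methylpent-4-en-1-yl]-4-[(triisopropylsilyl)oxy]cyclohex-3-ene-1-carbaldehyde | C1(O[Si](C(C)C)(C(C)C)C(C)C)=CC[C@](C)(C=O)[C@@H](CC[C@@H](C)C=C)C1 | intermediate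
7 | (1S,2S)-1-methyl-2-[(3R)-3-methylpent-4-en-1-yl]-4-oxocyclohexane-1-carbaldehyde | O=C1CC[C@](C)(C=O)[C@@H](CC[C@@H](C)C=C)C1 | intermediate
8 | (1S,2S)-1-methyl-2-[(3R)-3-methylpent-4-en-1-yl]-4-oxocyclohexane-1-carboxylic acid | O=C1CC[C@](C)(C(=O)O)[C@@H](CC[C@@H](C)C=C)C1 | intermediate
9 | methyl (1S,2S)-1-methyl-2-[(3R)-3-methylpent-4-en-1-yl]-4-oxocyclohexane-1-carboxylate | O=C1CC[C@](C)(C(=O)OC)[C@@H](CC[C@@H](C)C=C)C1 | intermediate
10 | methyl (1S,2S)-1-methyl-2-[(3R)-3-methyl-4-oxopentyl]-4-oxocyclohexane-1-carboxylate | O=C1CC[C@](C)(C(=O)OC)[C@@H](CC[C@@H](C)C(C)=O)C1 | intermediate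
11 | methyl (1S,6R,8aS)-5-hydroxy-1,5,6-trimethyl-4-oxodecahydronaphthalene-1-carboxylate (ring-B ketol, C9 and C10 unassigned, not isolated) | CC1(O)C2C(=O)CC[C@](C)(C(=O)OC)[C@H]2CC[C@H]1C | intermediate
12 | methyl (1S,6R,8aS)-1,5,6-trimethyl-4-oxo-1,2,3,4,6,7,8,8a-octahydronaphthalene-1-carboxylate | CC1=C2C(=O)CC[C@](C)(C(=O)OC)[C@H]2CC[C@H]1C | intermediate
13 | propa-1,2-diene (allene) | C=C=C | starting material
14 | cis-fused methylenecyclobutane photoadduct (4S,5S,8R,9S,10R) | C=C1C[C@]2(C)[C@]13C(=O)CC[C@](C)(C(=O)OC)[C@H]3CC[C@H]2C | intermediate
15 | (1S)-C1 alcohol of 14 | C=C1C[C@]2(C)[C@]13[C@@H](O)CC[C@](C)(C(=O)OC)[C@H]3CC[C@H]2C | intermediate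
16 | C1 methanesulfonate of 15 | C=C1C[C@]2(C)[C@]13[C@@H](OS(C)(=O)=O)CC[C@](C)(C(=O)OC)[C@H]3CC[C@H]2C | intermediate
17 | spiro 1,2,4-trioxolane (ozonide) of 16 at C12 (spiro centre unassigned, not isolated) | C1OOC2(O1)C[C@]3(C)[C@]24[C@@H](OS(C)(=O)=O)CC[C@](C)(C(=O)OC)[C@H]4CC[C@H]3C | intermediate
18 | cyclobutanone mesylate (C12 ketone) | O=C1C[C@]2(C)[C@]13[C@@H](OS(C)(=O)=O)CC[C@](C)(C(=O)OC)[C@H]3CC[C@H]2C | intermediate
19 | methyl (1S,5S,6R,8aS)-5-(2-methoxy-2-oxoethyl)-1,5,6-trimethyl-1,2,3,5,6,7,8,8a-octahydronaphthalene-1-carboxylate | COC(=O)C[C@]1(C)C2=CCC[C@](C)(C(=O)OC)[C@H]2CC[C@H]1C | intermediate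
20 | methyl (1S,5S,6R,8aS)-5-(2-hydroxyethyl)-1,5,6-trimethyl-1,2,3,5,6,7,8,8a-octahydronaphthalene-1-carboxylate | OCC[C@]1(C)C2=CCC[C@](C)(C(=O)OC)[C@H]2CC[C@H]1C | intermediate
21 | methyl (1S,5S,6R,8aS)-5-(2-iodoethyl)-1,5,6-trimethyl-1,2,3,5,6,7,8,8a-octahydronaphthalene-1-carboxylate | ICC[C@]1(C)C2=CCC[C@](C)(C(=O)OC)[C@H]2CC[C@H]1C | intermediate
22 | but-2-yn-1-ol | CC#CCO | starting material
23 | tert-butyl(but-2-yn-1-yloxy)dimethylsilane | CC#CCO[Si](C)(C)C(C)(C)C | intermediate
24 | (E)-alkenylzirconocene chloride, zirconium on the methyl-bearing carbon (not isolated) | C/C(=C\CO[Si](C)(C)C(C)(C)C)[Zr](Cl)(C1C=CC=C1)C1C=CC=C1 | intermediate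
25 | (E)-tert-butyl[(3-iodobut-2-en-1-yl)oxy]dimethylsilane | C/C(I)=C\CO[Si](C)(C)C(C)(C)C | intermediate
26 | alkylzinc iodide from 21 (IZnCH2CH2– on C9, not isolated) | I[Zn]CC[C@]1(C)C2=CCC[C@](C)(C(=O)OC)[C@H]2CC[C@H]1C | intermediate
27 | methyl (1S,5S,6R,8aS)-5-[(3E)-5-[(tert-butyldimethylsilyl)oxy]-3-methylpent-3-en-1-yl]-1,5,6-trimethyl-1,2,3,5,6,7,8,8a-octahydronaphthalene-1-carboxylate | CC(C)(C)[Si](C)(C)OC/C=C(\C)CC[C@]1(C)C2=CCC[C@](C)(C(=O)OC)[C@H]2CC[C@H]1C | intermediate
28 | methyl (1S,5S,6R,8aS)-5-[(3E)-5-hydroxy-3-methylpent-3-en-1-yl]-1,5,6-trimethyl-1,2,3,5,6,7,8,8a-octahydronaphthalene-1-carboxylate | OC/C=C(\C)CC[C@]1(C)C2=CCC[C@](C)(C(=O)OC)[C@H]2CC[C@H]1C | intermediate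
29 | (1S,5S,6R,8aS)-5-[(3E)-5-hydroxy-3-methylpent-3-en-1-yl]-1,5,6-trimethyl-1,2,3,5,6,7,8,8a-octahydronaphthalene-1-carboxylic acid | OC/C=C(\C)CC[C@]1(C)C2=CCC[C@](C)(C(=O)O)[C@H]2CC[C@H]1C | intermediate
30 | (1S,5S,6R,8aS)-1,5,6-trimethyl-5-[(3E)-3-methyl-5-(propanoyloxy)pent-3-en-1-yl]-1,2,3,5,6,7,8,8a-octahydronaphthalene-1-carboxylic acid | CCC(=O)OC/C=C(\C)CC[C@]1(C)C2=CCC[C@](C)(C(=O)O)[C@H]2CC[C@H]1C | target

## Step count and least certain steps

Total: 22 steps. Longest linear sequence: 19 steps (steps 1, 2, 4–16 and 19–22); steps 3, 17 and 18 make the two side fragments.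

**Step 10 (key step).** Three processes can defeat it.
- Photoenolisation: the chromophore is an s-cis acylcyclohexene whose C20 methyl lies next to the carbonyl oxygen, so hydrogen transfer from C20 and deconjugation may compete with cycloaddition.
- Loss of regiocontrol: if the central allene carbon bonds to C9, the later cyclobutanone is not a β-relationship to C1 and cannot fragment.
- Loss of facial control: this would give the C9 epimer.

The fallback replaces the photochemical step by a sigmatropic transfer of the same two carbons. It sets out from 12. Reagent-controlled reduction with (S)-1-methyl-3,3-diphenyltetrahydro-1H,3H-pyrrolo[1,2-c][1,3,2]oxazaborole and BH3·SMe2 (the alkenyl side acting as the large group) would give the (1R)-allylic alcohol F1, whose C1–O bond lies on the face of H5. A Johnson–Claisen rearrangement of F1 (trimethyl orthoacetate, catalytic propanoic acid, xylene, 140 °C) forms C9–C11 suprafacially on that face and shifts the alkene to C1=C10. It comes back to the route directly at 19.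

**Step 4.** The cycloaddition of a β-substituted α-methyl enal may be slow, and the facial discrimination by the catalyst may be incomplete, which would give the ring-A diastereomer. The fallback uses a more nucleophilic diene and a different activation. It sets out from 3. Cycloaddition with (E)-1-(dimethylamino)-3-(tert-butyldimethylsilyloxy)buta-1,3-diene under the chiral Lewis acid (R,R)-(salen)CrSbF6 (salen = N,N'-bis(3,5-di-tert-butylsalicylidene)cyclohexane-1,2-diamine dianion) would give the amino silyl enol ether F2. Aqueous HF in MeCN removes the silyl group and dimethylamine to give the 4-formyl cyclohexenone F3. Conjugate reduction of F3 with [(Ph3P)CuH]6, which spares the vinyl group and the hindered aldehyde, comes back at 7.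

**Step 9.** Enolisation of the methyl ketone towards C8 before ring closure, or γ-deprotonation of the product, would erode the configuration at C8. The amine may also fail to dehydrate the tertiary ketol. The fallback replaces the reversible one-flask condensation by an irreversible two-stage closure. It sets out from 10. A titanium enolate aldol addition (TiCl4, Bu3N, CH2Cl2, −78 °C) is stopped at ketol 11, which is isolated. Syn-elimination of 11 with methyl N-(triethylammoniosulfonyl)carbamate (Burgess reagent) towards the acidified C10–H then comes back at 12. No compound outside the list is made.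

**Step 14 (with step 11).** The fragmentation needs the C1–O bond anti-periplanar to C10–C12. It fails if the hydride of step 11 entered from the C9 side, or if the cyclobutylcarbinyl mesylate ionises with ring expansion first. The fallback separates ring opening from alkene formation. It sets out from 14. Ozonolysis (O3; PPh3) gives the 1,3-diketone F4. Retro-Claisen opening with NaOMe in MeOH cuts C10–C12 to the keto diester F5. NaBH4 gives the C1 alcohol F6. Dehydration of F6 with the Burgess reagent comes back at 19, with the Δ1 regioisomer to be separated if it forms.

**Step 15.** Hydride may also attack the C4 ester, or the reduction may stop short, so that the two methyl esters are poorly distinguished. The fallback makes the two acyl groups chemically different. It sets out from 18. Fragmentation with LiSEt in THF instead of methoxide would give the S-ethyl thioester F7. NaBH4 in EtOH reduces a thioester far faster than a hindered methyl ester and comes back at 20.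

## Further compounds

F1 | step 10 | methyl (1S,4R,6R,8aS)-4-hydroxy-1,5,6-trimethyl-1,2,3,4,6,7,8,8a-octahydronaphthalene-1-carboxylate [(1R)-allylic alcohol in halimane numbering] | CC1=C2[C@H](O)CC[C@](C)(C(=O)OC)[C@H]2CC[C@H]1C
F2 | step 4 | 4-[(tert-butyldimethylsilyl)oxy]-2-(dimethylamino)-1-methyl-6-[(3R)-3-methylpent-4-en-1-yl]cyclohex-3-ene-1-carbaldehyde, quaternary carbon and chain-bearing carbon configured as in 6, amine-bearing carbon unassigned | CN(C)C1C=C(O[Si](C)(C)C(C)(C)C)C[C@H](CC[C@@H](C)C=C)[C@@]1(C)C=O
F3 | step 4 | 1-methyl-6-[(3R)-3-methylpent-4-en-1-yl]-4-oxocyclohex-2-ene-1-carbaldehyde, ring stereocentres as in 7 | O=C1C=C[C@](C)(C=O)[C@@H](CC[C@@H](C)C=C)C1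
F0 | step 9 | none | none
F4 | step 14 | 1,3-diketone: photoadduct 14 with a C12 ketone in place of the exocyclic methylene | O=C1C[C@]2(C)[C@]13C(=O)CC[C@](C)(C(=O)OC)[C@H]3CC[C@H]2C
F5 | step 14 | keto diester: 19 with a C1 ketone and C10–H (C10 epimers) | COC(=O)C[C@]1(C)C2C(=O)CC[C@](C)(C(=O)OC)[C@H]2CC[C@H]1C
F6 | step 14 | C1 alcohol of F5 (C1 and C10 unassigned) | COC(=O)C[C@]1(C)C2C(O)CC[C@](C)(C(=O)OC)[C@H]2CC[C@H]1C
F7 | step 15 | S-ethyl thioester analogue of 19 at C12 | CCSC(=O)C[C@]1(C)C2=CCC[C@](C)(C(=O)OC)[C@H]2CC[C@H]1C
A1 | alternative 1 | (E)-2-methylbut-2-enal | C/C=C(\C)C=O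
A2 | alternative 1 | (E)-1-(tert-butyldimethylsilyloxy)buta-1,3-diene | C=C/C=C/O[Si](C)(C)C(C)(C)C
A3 | alternative 1 | ring-B cyclohexene with C9 formyl, C10 silyloxy and cis C8/C9 methyl groups | O=C[C@]1(C)[C@H](O[Si](C)(C)C(C)(C)C)C=CC[C@H]1C
A4 | alternative 2 | cis-fused C1-keto octalin with a C6=C7 alkene and the silylated side chain | CC(C)(C)[Si](C)(C)OC/C=C(\C)CC[C@]1(C)[C@H]2C(=O)CC[C@](C)(C(=O)OC)[C@H]2C=C[C@H]1C
A5 | alternative 3 | ring-A geminal acid ester with the C1=C10 alkene | CC(C)(C)[Si](C)(C)OC/C=C(\C)CC[C@]1(C)C2=CCC[C@](C(=O)O)(C(=O)OC)[C@H]2CC[C@H]1C
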